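**Plan**

1. Retrosynthesis: cut C12–C13 first (sp3–sp2 Negishi coupling), then open ring B at C6–C7 and C8–C9 together. This removes C7–C8 as 4-methyl-1,3-dioxol-2-one and leaves a ring A iodo-enal, which is traced back to 2,2,6-trimethylcyclohexanone.
2. Enabling feature: the C7–C8 edge of ring B carries two cis (7β,8β) oxygens and the C17 methyl, so it is a masked methylvinylene carbonate. C6–C5–C10–C9 is a 4-pentenyl-type radical/acceptor pair that cannot close on itself (only 4-exo or 5-endo) but closes 6-exo once the two-carbon unit is inserted.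
3. Forward order: C10 quaternary centre by asymmetric allylation; exocyclic C5=C6 by Peterson olefination; C5–H by tethered cyclic hydroboration; arms differentiated to the iodo-enal; ring B by the radical annulation; side chain by Negishi coupling; carbonate exchanged for the 7-acetate last.
4. Stereochemistry: C10 from the chiral ligand; C5 from intramolecular B–H delivery; C8 and C9 (and C7 by relay through the cis-fused carbonate) from the chair transition state of the ring closure; the 13E alkene from syn-hydrozirconation.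

Key step: step 8

Remark: labdane numbering is used for positions (ring A C1–C5/C10, ring B C5–C10, side chain C11–C16, C17 on C8); 4-methyl-1,3-dioxol-2-one (13) is assumed to be purchasable.

**Step 1**
Reactants: 1 2,2,6-trimethylcyclohexan-1-one; 2 allyl chloroformate
Product: 3 prop-2-en-1-yl 2,6,6-trimethylcyclohex-1-en-1-yl carbonate
Conditions: LiN(SiMe3)2, THF, 0 °C; then 2, −78 to 25 °C
Reagents that add atoms: 2 allyl chloroformate, C=CCOC(Cl)=O
Why: Only C6–H of 1 is enolisable, so the base gives one tetrasubstituted enolate, which the chloroformate traps on oxygen (enol carbonate formation).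

**Step 2**
Reactants: 3 prop-2-en-1-yl 2,6,6-trimethylcyclohex-1-en-1-yl carbonate
Product: 4 (2R)-2,6,6-trimethyl-2-(prop-2-en-1-yl)cyclohexan-1-one
Conditions: Pd2(dba)3 (2.5 mol %), (R)-t-BuPHOX (6 mol %), THF, 25 °C
Reagents that add atoms: none
Why: Decarboxylative asymmetric allylic alkylation (Tsuji allylation) forms the C–C bond within the chiral pocket of the PHOX ligand and sets the quaternary centre (future C10), the (R)-ligand being chosen because the (S)-ligand is the one expected to give the 2S ketone in this substrate class.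

**Step 3**
Reactants: 4 (2R)-2,6,6-trimethyl-2-(prop-2-en-1-yl)cyclohexan-1-one; 5 (trimethylsilyl)methyllithium
Product: 7 (1R)-1,3,3-trimethyl-2-methylidene-1-(prop-2-en-1-yl)cyclohexane, via lithium alkoxide 6 (not isolated)
Conditions: 5, THF, 0 to 25 °C; then KOt-Bu, 50 °C
Reagents that add atoms: 5 (trimethylsilyl)methyllithium, [Li]C[Si](C)(C)C
Why: Peterson olefination, in which the small Me3SiCH2Li adds to the carbonyl flanked by two quaternary carbons where ylides are too bulky, and potassium-for-lithium exchange triggers syn elimination to the exocyclic C5=C6 alkene without forming a stereocentre.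

**Step 4**
Reactants: 7 (1R)-1,3,3-trimethyl-2-methylidene-1-(prop-2-en-1-yl)cyclohexane
Product: 9 3-[(1R,2S)-2-(hydroxymethyl)-1,3,3-trimethylcyclohexyl]propan-1-ol, via thexyl boracycle 8 (not isolated)
Conditions: thexylborane (from BH3·THF and 2,3-dimethylbut-2-ene), THF, 0 to 40 °C, high dilution; then NaOH, H2O2, 0 to 25 °C
Reagents that add atoms: hydrogen peroxide, OO
Why: Cyclic hydroboration of a 1,5-diene, in which thexylborane adds first to the terminal alkene (boron on C12) and the resulting dialkylborane reaches the shielded C5=C6 bond only intramolecularly, placing boron on C6 and hydrogen on C5 on the face of the C10 arm (also anti to the axial methyl groups on C4 and C10), which sets 5α-H before oxidation with retention.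

**Step 5**
Reactants: 9 3-[(1R,2S)-2-(hydroxymethyl)-1,3,3-trimethylcyclohexyl]propan-1-ol
Product: 10 (1R,2S)-2-(iodomethyl)-1-(3-iodopropyl)-1,3,3-trimethylcyclohexane
Conditions: I2, PPh3, imidazole, toluene, 80 °C
Reagents that add atoms: iodine, II
Why: Appel-type iodination converts both primary alcohols by SN2 displacement of the alkoxyphosphonium groups, heating being needed only for the hindered C6 position.

**Step 6**
Reactants: 10 (1R,2S)-2-(iodomethyl)-1-(3-iodopropyl)-1,3,3-trimethylcyclohexane
Product: 11 3-[(1R,2S)-2-(iodomethyl)-1,3,3-trimethylcyclohexyl]propanal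
Conditions: Me3NO, DMSO, 25 to 40 °C
Reagents that add atoms: trimethylamine N-oxide, C[N+](C)(C)[O-]
Why: Kornblum-type oxidation with an amine N-oxide begins with SN2 attack on carbon, which is fast at the unhindered C12 iodide and blocked at C6 by the two flanking quaternary carbons, so only C12 becomes the aldehyde.

**Step 7**
Reactants: 11 3-[(1R,2S)-2-(iodomethyl)-1,3,3-trimethylcyclohexyl]propanal
Product: 12 (2E)-3-[(1R,2S)-2-(iodomethyl)-1,3,3-trimethylcyclohexyl]prop-2-enal
Conditions: IBX, DMSO–fluorobenzene, 70 °C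
Reagents that add atoms: none
Why: IBX dehydrogenation of a saturated aldehyde through its enol gives the conjugated E-enal (the only β-hydrogens are on C9), and the E geometry keeps the carbonyl out of reach of the C6 radical in the next step.

**Step 8**
Reactants: 12 (2E)-3-[(1R,2S)-2-(iodomethyl)-1,3,3-trimethylcyclohexyl]prop-2-enal; 13 4-methyl-1,3-dioxol-2-one
Product: 16 (5S,7S,8R,9R,10S)-7,8-(carbonyldioxy)-13,14,15,16-tetranorlabdan-12-al, via C8 adduct radical 14 (not isolated), via C11 cyclised radical 15 (not isolated)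
Conditions: 13 (15 equiv), (Me3Si)3SiH and AIBN added by syringe pump, benzene, 80 °C, 0.01 M in 12
Reagents that add atoms: 13 4-methyl-1,3-dioxol-2-one, CC1=COC(=O)O1
Why: Proposed new method: the silyl radical abstracts iodine from 12 to give a primary C6 radical that cannot close onto its own enal (only 4-exo or 5-endo modes exist) and therefore adds to the unsubstituted carbon of 13 (C6–C7 bond); the resulting tertiary, oxygen-substituted C8 radical 14 closes ring B by 6-exo-trig attack on the enal β-carbon C9 (C8–C9 bond), and the α-formyl radical 15 takes hydrogen from the silane to carry the chain. The closest known reaction type is the tin- or silane-mediated radical [4+2] annulation (intermolecular Giese addition followed by 6-exo cyclisation onto an acrylate-type acceptor), and nucleophilic radicals are known to add to vinylene carbonates, but the combination with a 4-substituted vinylene carbonate as the two-carbon partner has not been described. Ring B closes through a chair transition state in which the dioxolanone is cis-fused (O7 equatorial, O8 axial), the C8 methyl is equatorial because an axial methyl would meet the axial C10 methyl, and C11 is equatorial, which gives 7β-O, 8β-O/8α-CH3 and 9β-CH2CHO as in the target. C8 and C9 are thus set in the ring closure under control of C10 and C5, whereas C7 is fixed in the intermolecular addition, for which the substrate offers no facial bias, and is only sorted afterwards: the 7α adduct can close solely with an axial C8 methyl and should end as open-chain reduced material or a separable 7,8-diepimer. The step needs attack at C5 rather than C4 of 13 (secured by the methyl group and the tertiary radical formed), 6-exo rather than 7-endo closure (secured by the polarisation of the enal) and addition to 13 before hydrogen transfer (secured by a large excess of 13 and slow addition of the silane).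

**Step 9**
Reactants: 16 (5S,7S,8R,9R,10S)-7,8-(carbonyldioxy)-13,14,15,16-tetranorlabdan-12-al
Product: 17 (5S,7S,8R,9R,10S)-12-hydroxy-13,14,15,16-tetranorlabdane-7,8-diyl carbonate
Conditions: NaBH4, THF–EtOH, 0 °C
Reagents that add atoms: none
Why: Borohydride reduction of the aldehyde, to which the cyclic carbonate is inert at 0 °C, and no stereocentre is touched.

**Step 10**
Reactants: 17 (5S,7S,8R,9R,10S)-12-hydroxy-13,14,15,16-tetranorlabdane-7,8-diyl carbonate
Product: 18 (5S,7S,8R,9R,10S)-12-iodo-13,14,15,16-tetranorlabdane-7,8-diyl carbonate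
Conditions: I2, PPh3, imidazole, CH2Cl2, 0 to 25 °C
Reagents that add atoms: iodine, II
Why: Appel-type iodination of the unhindered primary alcohol, with the carbonate keeping O8 masked so that the 8,12-ether cannot form from the activated alcohol.

**Step 11**
Reactants: 19 but-2-yn-1-ol
Product: 20 tert-butyl(but-2-yn-1-yloxy)dimethylsilane
Conditions: TBSCl, imidazole, CH2Cl2, 25 °C
Reagents that add atoms: tert-butyldimethylsilyl chloride, CC(C)(C)[Si](C)(C)Cl
Why: Standard silylation of a primary alcohol.

**Step 12**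
Reactants: 20 tert-butyl(but-2-yn-1-yloxy)dimethylsilane
Product: 22 tert-butyl{[(2E)-3-iodobut-2-en-1-yl]oxy}dimethylsilane, via alkenylzirconocene chloride 21 (not isolated)
Conditions: Cp2Zr(H)Cl (excess), THF, 50 °C; then I2, 0 °C
Reagents that add atoms: iodine, II
Why: Hydrozirconation adds Zr–H syn across the alkyne with zirconium on the carbon bearing the smaller methyl group (excess reagent equilibrates the regioisomers), and iodinolysis with retention gives the E-iodide with iodine trans to CH2OTBS.

**Step 13**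
Reactants: 18 (5S,7S,8R,9R,10S)-12-iodo-13,14,15,16-tetranorlabdane-7,8-diyl carbonate; 22 tert-butyl{[(2E)-3-iodobut-2-en-1-yl]oxy}dimethylsilane
Product: 24 (5S,7S,8R,9R,10S,13E)-15-[(tert-butyldimethylsilyl)oxy]labd-13-ene-7,8-diyl carbonate, via alkylzinc iodide 23 (not isolated)
Conditions: Zn dust (activated with Me3SiCl and BrCH2CH2Br), DMA, 40 °C; then 22, Pd(PPh3)4 (5 mol %), 25 to 45 °C
Reagents that add atoms: 22 tert-butyl{[(2E)-3-iodobut-2-en-1-yl]oxy}dimethylsilane, C/C(I)=C\CO[Si](C)(C)C(C)(C)C
Why: Negishi coupling, in which zinc inserts into the primary C–I bond without touching the carbonate and the palladium-catalysed sp3–sp2 coupling proceeds with retention of alkene geometry to give the 13E side chain.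

**Step 14**
Reactants: 24 (5S,7S,8R,9R,10S,13E)-15-[(tert-butyldimethylsilyl)oxy]labd-13-ene-7,8-diyl carbonate
Product: 25 (5S,7S,8R,9R,10S,13E)-15-[(tert-butyldimethylsilyl)oxy]labd-13-ene-7,8-diol
Conditions: LiOH, THF–MeOH–H2O, 40 °C
Reagents that add atoms: none
Why: Base hydrolysis of the cyclic carbonate frees the cis-diol, the silyl ether and the alkene being stable to LiOH.

**Step 15**
Reactants: 25 (5S,7S,8R,9R,10S,13E)-15-[(tert-butyldimethylsilyl)oxy]labd-13-ene-7,8-diol; 26 acetic anhydride
Product: 27 (5S,7S,8R,9R,10S,13E)-15-[(tert-butyldimethylsilyl)oxy]-8-hydroxylabd-13-en-7-yl acetate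
Conditions: 26, pyridine, DMAP (cat.), CH2Cl2, 0 to 25 °C
Reagents that add atoms: 26 acetic anhydride, CC(=O)OC(C)=O
Why: DMAP-catalysed acylation takes the secondary equatorial 7β-hydroxyl, whereas the tertiary axial 8β-hydroxyl does not react under these conditions and C15 is still silylated.

**Step 16**
Reactants: 27 (5S,7S,8R,9R,10S,13E)-15-[(tert-butyldimethylsilyl)oxy]-8-hydroxylabd-13-en-7-yl acetate
Product: 28 (5S,7S,8R,9R,10S,13E)-8,15-dihydroxylabd-13-en-7-yl acetate
Conditions: HF·pyridine, THF–pyridine, 0 °C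
Reagents that add atoms: none
Why: Fluoride cleavage of the primary silyl ether under mildly acidic conditions leaves the acetate in place (no base to promote acyl migration or hydrolysis) and gives the target.

**Compound list**

1 | 2,2,6-trimethylcyclohexan-1-one (racemic) | CC1CCCC(C)(C)C1=O | starting material
2 | allyl chloroformate | C=CCOC(Cl)=O | starting material
3 | prop-2-en-1-yl 2,6,6-trimethylcyclohex-1-en-1-yl carbonate | C=CCOC(=O)OC1=C(C)CCCC1(C)C | intermediate
4 | (2R)-2,6,6-trimethyl-2-(prop-2-en-1-yl)cyclohexan-1-one | O=C1C(C)(C)CCC[C@]1(C)CC=C | intermediate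
5 | (trimethylsilyl)methyllithium | [Li]C[Si](C)(C)C | starting material
6 | lithium (6R)-2,2,6-trimethyl-6-(prop-2-en-1-yl)-1-[(trimethylsilyl)methyl]cyclohexan-1-olate (carbinol centre either way) | [Li+].[O-]C1(C[Si](C)(C)C)C(C)(C)CCC[C@]1(C)CC=C | intermediate
7 | (1R)-1,3,3-trimethyl-2-methylidene-1-(prop-2-en-1-yl)cyclohexane | C=C1C(C)(C)CCC[C@]1(C)CC=C | intermediate
8 | thexyl boracycle (boron bonded to C6 and C12 of the ring A fragment, H5 cis to the C10 arm) | CC(C)C(C)(C)B1C[C@H]2C(C)(C)CCC[C@]2(C)CCC1 | intermediate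
9 | 3-[(1R,2S)-2-(hydroxymethyl)-1,3,3-trimethylcyclohexyl]propan-1-ol | OC[C@H]1C(C)(C)CCC[C@]1(C)CCCO | intermediate
10 | (1R,2S)-2-(iodomethyl)-1-(3-iodopropyl)-1,3,3-trimethylcyclohexane | IC[C@H]1C(C)(C)CCC[C@]1(C)CCCI | intermediate
11 | 3-[(1R,2S)-2-(iodomethyl)-1,3,3-trimethylcyclohexyl]propanal | IC[C@H]1C(C)(C)CCC[C@]1(C)CCC=O | intermediate
12 | (2E)-3-[(1R,2S)-2-(iodomethyl)-1,3,3-trimethylcyclohexyl]prop-2-enal | IC[C@H]1C(C)(C)CCC[C@]1(C)/C=C/C=O | intermediate
13 | 4-methyl-1,3-dioxol-2-one | CC1=COC(=O)O1 | starting material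
14 | C8 adduct radical (tertiary dioxolanonyl radical, C6–C7 bond formed, 7β-oxygen) | C[C]1OC(=O)O[C@H]1C[C@H]2C(C)(C)CCC[C@]2(C)/C=C/C=O | intermediate
15 | C11 cyclised radical (α-formyl radical, ring B closed) | O=C1O[C@H]2C[C@H]3C(C)(C)CCC[C@]3(C)[C@@H]([CH]C=O)[C@@]2(C)O1 | intermediate
16 | (5S,7S,8R,9R,10S)-7,8-(carbonyldioxy)-13,14,15,16-tetranorlabdan-12-al | O=C1O[C@H]2C[C@H]3C(C)(C)CCC[C@]3(C)[C@@H](CC=O)[C@@]2(C)O1 | intermediate
17 | (5S,7S,8R,9R,10S)-12-hydroxy-13,14,15,16-tetranorlabdane-7,8-diyl carbonate | O=C1O[C@H]2C[C@H]3C(C)(C)CCC[C@]3(C)[C@@H](CCO)[C@@]2(C)O1 | intermediate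
18 | (5S,7S,8R,9R,10S)-12-iodo-13,14,15,16-tetranorlabdane-7,8-diyl carbonate | O=C1O[C@H]2C[C@H]3C(C)(C)CCC[C@]3(C)[C@@H](CCI)[C@@]2(C)O1 | intermediate
19 | but-2-yn-1-ol | CC#CCO | starting material
20 | tert-butyl(but-2-yn-1-yloxy)dimethylsilane | CC#CCO[Si](C)(C)C(C)(C)C | intermediate
21 | (E)-alkenylzirconocene chloride (zirconium on C3, trans to CH2OTBS) | C/C(=C\CO[Si](C)(C)C(C)(C)C)[Zr](Cl)(C1C=CC=C1)C1C=CC=C1 | intermediate
22 | tert-butyl{[(2E)-3-iodobut-2-en-1-yl]oxy}dimethylsilane | C/C(I)=C\CO[Si](C)(C)C(C)(C)C | intermediate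
23 | alkylzinc iodide from 18 (zinc on C12) | O=C1O[C@H]2C[C@H]3C(C)(C)CCC[C@]3(C)[C@@H](CC[Zn]I)[C@@]2(C)O1 | intermediate
24 | (5S,7S,8R,9R,10S,13E)-15-[(tert-butyldimethylsilyl)oxy]labd-13-ene-7,8-diyl carbonate | O=C1O[C@H]2C[C@H]3C(C)(C)CCC[C@]3(C)[C@@H](CC/C(C)=C/CO[Si](C)(C)C(C)(C)C)[C@@]2(C)O1 | intermediate
25 | (5S,7S,8R,9R,10S,13E)-15-[(tert-butyldimethylsilyl)oxy]labd-13-ene-7,8-diol | O[C@H]1C[C@H]2C(C)(C)CCC[C@]2(C)[C@@H](CC/C(C)=C/CO[Si](C)(C)C(C)(C)C)[C@@]1(C)O | intermediate
26 | acetic anhydride | CC(=O)OC(C)=O | starting material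
27 | (5S,7S,8R,9R,10S,13E)-15-[(tert-butyldimethylsilyl)oxy]-8-hydroxylabd-13-en-7-yl acetate | CC(=O)O[C@H]1C[C@H]2C(C)(C)CCC[C@]2(C)[C@@H](CC/C(C)=C/CO[Si](C)(C)C(C)(C)C)[C@@]1(C)O | intermediate
28 | (5S,7S,8R,9R,10S,13E)-8,15-dihydroxylabd-13-en-7-yl acetate (7β-acetoxy, 8β-hydroxy) | CC(=O)O[C@H]1C[C@H]2C(C)(C)CCC[C@]2(C)[C@@H](CC/C(C)=C/CO)[C@@]1(C)O | target

**Totals**

Total step count: 16. Longest linear sequence: 14 steps (steps 1–10 and 13–16, from 2,2,6-trimethylcyclohexanone); the alkenyl iodide 22 is made in 2 steps (11–12).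

**Steps most likely to fail**

1. Step 8 (proposed new method). What may go wrong: non-selective facial approach of 13 to the C6 radical, which would divert up to half of the material away from the productive 7β adduct, and hydrogen transfer to the C6 or C8 radical before the second C–C bond forms. Fallback with known reactions, setting out from 12 and coming back at 27: iodide 12 is coupled with 2-[(4-methoxybenzyl)oxy]propanoyl chloride F1 (from the acid and oxalyl chloride) by nickel-catalysed reductive acylation (NiCl2(dme), 4,4'-di-tert-butyl-2,2'-bipyridine, Mn powder, DMA). This gives the α-alkoxy ketone (2E)-3-[(1R,2S)-2-{3-[(4-methoxybenzyl)oxy]-2-oxobutyl}-1,3,3-trimethylcyclohexyl]prop-2-enal F2, in which C6–C7 is in place and C7 is a carbonyl carbon, so no stereocentre is set in the intermolecular event. DBU in MeCN then closes ring B by a 6-exo intramolecular Michael addition of the C8 enolate to the enal; under equilibrating conditions this should place the C8 methyl and the C9 arm equatorial and the ether oxygen axial, giving 8β-[(4-methoxybenzyl)oxy]-7-oxo-13,14,15,16-tetranorlabdan-12-al F3. NaBH4 reduces both carbonyl groups, with hydride entering C7 axially from the α face, to give the 7β,12-diol F4. I2/PPh3/imidazole converts the primary alcohol into the 12-iodo-7β-ol F5, and Ac2O/DMAP gives the 12-iodo 7-acetate F6. Zinc insertion gives the alkylzinc iodide F7, which is coupled with 22 under Pd(PPh3)4 to give the 8-O-(4-methoxybenzyl) ether of 27 F8. DDQ in wet CH2Cl2 removes the 4-methoxybenzyl group and returns 27.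

2. Step 4. What may go wrong: the second, intramolecular hydroboration of the shielded exocyclic alkene may be outrun by intermolecular B–H transfer (oligomeric boranes), with loss of the face control at C5. Fallback, setting out from 7 and coming back at 9: the two alkenes are addressed one after the other without a tether. 9-BBN followed by NaOH/H2O2 hydroborates only the allyl group and gives 3-[(1R)-1,3,3-trimethyl-2-methylidenecyclohexyl]propan-1-ol F9, which is silylated (TBDPSCl, imidazole) to the bulky ether tert-butyl{3-[(1R)-1,3,3-trimethyl-2-methylidenecyclohexyl]propoxy}diphenylsilane F10. BH3·SMe2 then NaOH/H2O2 attacks the exocyclic alkene of the conformer with equatorial arm and axial C10 methyl, anti to the axial methyl groups, to give [(1S,2R)-2-{3-[(tert-butyldiphenylsilyl)oxy]propyl}-2,6,6-trimethylcyclohexyl]methanol F11 after separation from its C5 epimer, and TBAF returns 9.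

3. Step 3. What may go wrong: sluggish addition to the carbonyl group between two quaternary carbons, or slow elimination of the hindered β-silyl alkoxide. Fallback, setting out from 4 and coming back at 7: MeLi/CeCl3 (THF, −78 °C) gives the tertiary alcohol (2R)-1,2,6,6-tetramethyl-2-(prop-2-en-1-yl)cyclohexan-1-ol F12. Dehydration with SOCl2/pyridine can only go toward the new methyl group, because both ring neighbours are quaternary, and returns 7.

**Further compounds**

F1 | step 8 | 2-[(4-methoxybenzyl)oxy]propanoyl chloride (racemic) | COc1ccc(COC(C)C(Cl)=O)cc1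
F2 | step 8 | (2E)-3-[(1R,2S)-2-{3-[(4-methoxybenzyl)oxy]-2-oxobutyl}-1,3,3-trimethylcyclohexyl]prop-2-enal | COc1ccc(COC(C)C(=O)C[C@H]2C(C)(C)CCC[C@]2(C)/C=C/C=O)cc1
F3 | step 8 | (5S,8R,9R,10S)-8-[(4-methoxybenzyl)oxy]-7-oxo-13,14,15,16-tetranorlabdan-12-al | O=C1C[C@H]2C(C)(C)CCC[C@]2(C)[C@@H](CC=O)[C@@]1(C)OCc1ccc(OC)cc1
F4 | step 8 | (5S,7S,8R,9R,10S)-8-[(4-methoxybenzyl)oxy]-13,14,15,16-tetranorlabdane-7,12-diol | O[C@H]1C[C@H]2C(C)(C)CCC[C@]2(C)[C@@H](CCO)[C@@]1(C)OCc1ccc(OC)cc1
F5 | step 8 | (5S,7S,8R,9R,10S)-12-iodo-8-[(4-methoxybenzyl)oxy]-13,14,15,16-tetranorlabdan-7-ol | O[C@H]1C[C@H]2C(C)(C)CCC[C@]2(C)[C@@H](CCI)[C@@]1(C)OCc1ccc(OC)cc1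
F6 | step 8 | (5S,7S,8R,9R,10S)-12-iodo-8-[(4-methoxybenzyl)oxy]-13,14,15,16-tetranorlabdan-7-yl acetate | CC(=O)O[C@H]1C[C@H]2C(C)(C)CCC[C@]2(C)[C@@H](CCI)[C@@]1(C)OCc1ccc(OC)cc1
F7 | step 8 | alkylzinc iodide from F6 (zinc on C12) | CC(=O)O[C@H]1C[C@H]2C(C)(C)CCC[C@]2(C)[C@@H](CC[Zn]I)[C@@]1(C)OCc1ccc(OC)cc1
F8 | step 8 | (5S,7S,8R,9R,10S,13E)-15-[(tert-butyldimethylsilyl)oxy]-8-[(4-methoxybenzyl)oxy]labd-13-en-7-yl acetate | CC(=O)O[C@H]1C[C@H]2C(C)(C)CCC[C@]2(C)[C@@H](CC/C(C)=C/CO[Si](C)(C)C(C)(C)C)[C@@]1(C)OCc1ccc(OC)cc1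
F9 | step 4 | 3-[(1R)-1,3,3-trimethyl-2-methylidenecyclohexyl]propan-1-ol | C=C1C(C)(C)CCC[C@]1(C)CCCO
F10 | step 4 | tert-butyl{3-[(1R)-1,3,3-trimethyl-2-methylidenecyclohexyl]propoxy}diphenylsilane | C=C1C(C)(C)CCC[C@]1(C)CCCO[Si](c1ccccc1)(c1ccccc1)C(C)(C)C
F11 | step 4 | [(1S,2R)-2-{3-[(tert-butyldiphenylsilyl)oxy]propyl}-2,6,6-trimethylcyclohexyl]methanol | OC[C@H]1C(C)(C)CCC[C@]1(C)CCCO[Si](c1ccccc1)(c1ccccc1)C(C)(C)C
F12 | step 3 | (2R)-1,2,6,6-tetramethyl-2-(prop-2-en-1-yl)cyclohexan-1-ol (carbinol centre either way) | CC1(O)C(C)(C)CCC[C@]1(C)CC=C
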